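## Retrosynthetic overview

1. The C40 chain is cut at C11'=C12' and C11=C12 into three pieces: the ε-end C15 phosphonium salt 20 (from (R)-α-ionone, which brings the 6'R ring ready-made), the C10 dialdehyde 21 and the acetylenic C15 phosphonium salt 17, joined by two Wittig reactions.
2. Salt 17 comes from a Sonogashira coupling (C8–C9) of ring alkyne 12 with the (E)-enol triflate 14. The alkyne carbon C7 is the ester carbon delivered by the ring-forming step (ester → aldehyde → Colvin rearrangement), and the C5 methyl replaces a temporary oxygen (enol phosphate → CH3).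
3. The hydroxylated ring (carotenoid numbering: C1 = CMe2, C3 = CHOH, C5 = C–CH3, C6 = C–alkyne) is built in one flask by an enantioselective [3+3] annulation of aldehyde 2 with the bis-silyl dienolate 3 of methyl acetoacetate. It forms C3–C4 (aldol addition, sets 3R) and C1–C6 (tertiary-cation alkylation, creates the quaternary carbon).
4. Enabling feature: in this cyclohexene ring the carbinol carbon C3 and the quaternary carbon C1 stand 1,3 across C2 (an aldehyde and a tertiary cation on one three-carbon chain). They face C4 and C6, which flank C5; with C5 written as a carbonyl, C4 and C6 are the two nucleophilic carbons of an acetoacetate whose ester carbon is C7.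
5. Order of ring formation: the hydroxy-cyclohexene ring in step 2; no other ring is formed.

Key step: step 2

Remark 1: compounds 3, 18 and 21 are taken as purchasable; 3 is used as the supplied E/Z mixture at the ketene acetal, which is without consequence.
Remark 2: the Ti/BINOL aldol addition is assumed to attack the Re face of aldehyde 2 with (R)-BINOL; should the opposite sense be found, (S)-BINOL is used.
Remark 3: atoms are numbered as in carotenoid nomenclature; the CIP descriptor at C3 changes with the substituent at C5 (S in 4–8, R from 9 on) while the spatial arrangement stays the same.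

## Route

Step 1
Reactants: 1 3-methoxy-3-methylbutan-1-ol
Product: 2 3-methoxy-3-methylbutanal
Conditions: TEMPO (5 mol %), PhI(OAc)2, CH2Cl2, rt
Reagents that add atoms: none
Why: Oxoammonium (TEMPO/PhI(OAc)2) oxidation of a primary alcohol stops at the aldehyde under neutral conditions, so the β-methoxy group should not be eliminated.

Step 2
Reactants: 2 3-methoxy-3-methylbutanal; 3 1-methoxy-1,3-bis[(trimethylsilyl)oxy]buta-1,3-diene
Product: 6 methyl (4S)-2,4-dihydroxy-6,6-dimethylcyclohex-1-ene-1-carboxylate, via aldol adduct 4 (not isolated), via silyl ether 5 (not isolated)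
Conditions: (R)-BINOL (10 mol %), Ti(OiPr)4 (10 mol %), 4 Å MS, THF, −78 °C → rt; THF removed in the same flask, CH2Cl2, TiCl4 (2.5 equiv), −78 → −20 °C; cold aq. HCl
Reagents that add atoms: none
Why: Proposed new method: a chiral Ti–BINOLate-catalysed Mukaiyama aldol addition of the terminal carbon of diene 3 to the Re face of aldehyde 2 makes C3–C4 and, after silyl transfer, leaves the β-silyloxy enoate 4; its enol-ether carbon (future C6) is then alkylated intramolecularly by the tertiary carbocation that TiCl4 releases from the chelated methyl ether at C1, which makes C1–C6 and, after loss of the silyl group, the enolised β-keto ester. The closest known reactions are the TiCl4-mediated [3+3] cyclisations of 1,3-bis(silyloxy)dienes with 1,3-dielectrophiles, the Ti/BINOL-catalysed aldol addition of this same diene to aldehydes and the Lewis-acid α-tert-alkylation of silyl enol ethers; new is their union in one flask with an aldehyde/tertiary ether pair as the dielectrophile. The six-membered ring closes in a 6-(enolendo)-exo-tet mode of SN1 type through a planar cation, so no trajectory problem arises and the geometry of the enol ether does not matter. The only new stereocentre, C3, is set in the aldol stage by the BINOL ligand (Re-face attack, S descriptor in 4–8, the 3R arrangement of the target) and is untouched by the ring closure because C3 is secondary and does not ionise. The step needs terminal (C4) rather than internal attack of the diene on the aldehyde, which is the inherent regiochemistry of this diene; it also needs C- rather than O-alkylation and ring closure rather than proton loss at the cation stage, which the intramolecular six-membered C-attack and the reversibility of O-tert-alkylation under TiCl4 should secure, and the mixture is kept at or below −20 °C so that the β-oxygen at C3 is not eliminated.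

Step 3
Reactants: 6 methyl (4S)-2,4-dihydroxy-6,6-dimethylcyclohex-1-ene-1-carboxylate
Product: 7 methyl (4S)-4-[(tert-butyldimethylsilyl)oxy]-2-hydroxy-6,6-dimethylcyclohex-1-ene-1-carboxylate
Conditions: TBSCl (1.1 equiv), imidazole, DMF, 0 °C → rt; aq. citric acid wash
Reagents that add atoms: tert-butyldimethylsilyl chloride, CC(C)(C)[Si](C)(C)Cl
Why: Silyl ether formation at the only alcohol; the hydrogen-bonded enol is far less nucleophilic, any enol silyl ether should be cleaved by the mild acid wash, and C3 is not touched.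

Step 4
Reactants: 7 methyl (4S)-4-[(tert-butyldimethylsilyl)oxy]-2-hydroxy-6,6-dimethylcyclohex-1-ene-1-carboxylate
Product: 9 methyl (4R)-4-[(tert-butyldimethylsilyl)oxy]-2,6,6-trimethylcyclohex-1-ene-1-carboxylate, via enol phosphate 8 (not isolated)
Conditions: NaH, ClP(O)(OEt)2, THF, 0 °C; then Fe(acac)3 (5 mol %), MeMgBr, THF/NMP, −20 → 0 °C
Reagents that add atoms: methylmagnesium bromide, C[Mg]Br
Why: O-Phosphorylation of the sodium enolate gives the cyclic enol phosphate, whose C–O bond is exchanged for methyl in an iron-catalysed Kumada-type cross-coupling; this turns the temporary C5 oxygen into the C5 methyl group and fixes the double bond at C5=C6.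

Step 5
Reactants: 9 methyl (4R)-4-[(tert-butyldimethylsilyl)oxy]-2,6,6-trimethylcyclohex-1-ene-1-carboxylate
Product: 10 {(4R)-4-[(tert-butyldimethylsilyl)oxy]-2,6,6-trimethylcyclohex-1-en-1-yl}methanol
Conditions: i-Bu2AlH (2.5 equiv), CH2Cl2, −78 → 0 °C; aq. potassium sodium tartrate
Reagents that add atoms: none
Why: 1,2-Hydride reduction of the hindered conjugated ester to the allylic alcohol; the silyl ether is inert.

Step 6
Reactants: 10 {(4R)-4-[(tert-butyldimethylsilyl)oxy]-2,6,6-trimethylcyclohex-1-en-1-yl}methanol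
Product: 11 (4R)-4-[(tert-butyldimethylsilyl)oxy]-2,6,6-trimethylcyclohex-1-ene-1-carbaldehyde
Conditions: MnO2 (activated, excess), CH2Cl2, rt
Reagents that add atoms: none
Why: Allylic oxidation with MnO2 should stop cleanly at the enal.

Step 7
Reactants: 11 (4R)-4-[(tert-butyldimethylsilyl)oxy]-2,6,6-trimethylcyclohex-1-ene-1-carbaldehyde
Product: 12 tert-butyl{[(1R)-4-ethynyl-3,5,5-trimethylcyclohex-3-en-1-yl]oxy}dimethylsilane
Conditions: Me3SiCHN2, n-BuLi, THF, −78 °C → rt
Reagents that add atoms: (trimethylsilyl)diazomethane, C[Si](C)(C)C=[N+]=[N-]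
Why: Colvin rearrangement: addition of lithiated (trimethylsilyl)diazomethane, Peterson-type loss of Me3SiOLi and N2 gives an alkylidene carbene whose 1,2-hydrogen shift furnishes the terminal alkyne (C7 is the former aldehyde carbon, C8 the reagent carbon).

Step 8
Reactants: 13 ethyl acetoacetate
Product: 14 ethyl (2E)-3-{[(trifluoromethyl)sulfonyl]oxy}but-2-enoate
Conditions: Tf2O, aq. Me4NOH, toluene, 5 °C → rt
Reagents that add atoms: trifluoromethanesulfonic anhydride, O=S(=O)(OS(=O)(=O)C(F)(F)F)C(F)(F)F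
Why: Biphasic O-sulfonylation of the acetoacetate enolate; with the non-coordinating tetramethylammonium counter-ion the non-chelated enolate reacts, which should give the (E)-enol triflate (triflate anti to the ester).

Step 9
Reactants: 12 tert-butyl{[(1R)-4-ethynyl-3,5,5-trimethylcyclohex-3-en-1-yl]oxy}dimethylsilane; 14 ethyl (2E)-3-{[(trifluoromethyl)sulfonyl]oxy}but-2-enoate
Product: 15 ethyl (2E)-5-{(4R)-4-[(tert-butyldimethylsilyl)oxy]-2,6,6-trimethylcyclohex-1-en-1-yl}-3-methylpent-2-en-4-ynoate
Conditions: Pd(PPh3)2Cl2 (3 mol %), CuI (6 mol %), Et3N, THF, rt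
Reagents that add atoms: none
Why: Sonogashira coupling of the terminal alkyne with the enol triflate proceeds with retention of the double-bond geometry and so forms C8–C9 with the 9E configuration.

Step 10
Reactants: 15 ethyl (2E)-5-{(4R)-4-[(tert-butyldimethylsilyl)oxy]-2,6,6-trimethylcyclohex-1-en-1-yl}-3-methylpent-2-en-4-ynoate
Product: 16 (2E)-5-{(4R)-4-[(tert-butyldimethylsilyl)oxy]-2,6,6-trimethylcyclohex-1-en-1-yl}-3-methylpent-2-en-4-yn-1-ol
Conditions: i-Bu2AlH (2.5 equiv), CH2Cl2, −78 °C; aq. potassium sodium tartrate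
Reagents that add atoms: none
Why: 1,2-Reduction of the enynoate to the allylic alcohol at low temperature should leave the alkyne, the alkene geometry and the silyl ether untouched.

Step 11
Reactants: 16 (2E)-5-{(4R)-4-[(tert-butyldimethylsilyl)oxy]-2,6,6-trimethylcyclohex-1-en-1-yl}-3-methylpent-2-en-4-yn-1-ol
Product: 17 {(2E)-5-[(4R)-4-hydroxy-2,6,6-trimethylcyclohex-1-en-1-yl]-3-methylpent-2-en-4-yn-1-yl}triphenylphosphonium bromide
Conditions: PPh3·HBr (1.5 equiv), MeOH, rt
Reagents that add atoms: triphenylphosphine hydrobromide, Br.c1ccc(cc1)P(c1ccccc1)c1ccccc1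
Why: The primary allylic alcohol is converted through the allylic bromide into the phosphonium salt with the geometry retained, while the acidic methanol removes the silyl ether; the homoallylic C3–OH is not prone to ionisation.

Step 12
Reactants: 18 (3E)-4-[(1R)-2,6,6-trimethylcyclohex-2-en-1-yl]but-3-en-2-one ((R)-α-ionone)
Product: 19 (1E)-3-methyl-1-[(1R)-2,6,6-trimethylcyclohex-2-en-1-yl]penta-1,4-dien-3-ol (both epimers at the carbinol carbon)
Conditions: CH2=CHMgBr, THF, −20 → 0 °C; aq. NH4Cl
Reagents that add atoms: vinylmagnesium bromide, C=C[Mg]Br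
Why: Grignard 1,2-addition to the enone carbonyl; the new carbinol centre forms as both epimers, which is of no consequence because it becomes sp2 in the next step, and C6' is not involved.

Step 13
Reactants: 19 (1E)-3-methyl-1-[(1R)-2,6,6-trimethylcyclohex-2-en-1-yl]penta-1,4-dien-3-ol
Product: 20 {(2E,4E)-3-methyl-5-[(1R)-2,6,6-trimethylcyclohex-2-en-1-yl]penta-2,4-dien-1-yl}triphenylphosphonium bromide
Conditions: PPh3·HBr, MeOH, 0 °C → rt
Reagents that add atoms: triphenylphosphine hydrobromide, Br.c1ccc(cc1)P(c1ccccc1)c1ccccc1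
Why: Ionisation of the tertiary bis-allylic alcohol and capture of the pentadienyl cation by PPh3 at the unhindered terminus (allylic transposition) should give the C15 Wittig salt, mainly with the E trisubstituted double bond and with C6' unchanged.

Step 14
Reactants: 20 {(2E,4E)-3-methyl-5-[(1R)-2,6,6-trimethylcyclohex-2-en-1-yl]penta-2,4-dien-1-yl}triphenylphosphonium bromide; 21 (2E,4E,6E)-2,7-dimethylocta-2,4,6-trienedial (3 equiv)
Product: 24 (2E,4E,6E,8E,10E,12E)-2,7,11-trimethyl-13-[(1R)-2,6,6-trimethylcyclohex-2-en-1-yl]trideca-2,4,6,8,10,12-hexaenal, via ylide 22 (not isolated), via 8Z isomer 23 (not isolated)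
Conditions: NaOMe, MeOH/CH2Cl2, 0 °C → rt; then heptane, reflux, Ar, dark
Reagents that add atoms: none
Why: Wittig olefination of one aldehyde group of the symmetrical dialdehyde (used in excess) forms C11'=C12'; the hindered Z isomer should isomerise thermally to the all-E aldehyde.

Step 15
Reactants: 17 {(2E)-5-[(4R)-4-hydroxy-2,6,6-trimethylcyclohex-1-en-1-yl]-3-methylpent-2-en-4-yn-1-yl}triphenylphosphonium bromide; 24 (2E,4E,6E,8E,10E,12E)-2,7,11-trimethyl-13-[(1R)-2,6,6-trimethylcyclohex-2-en-1-yl]trideca-2,4,6,8,10,12-hexaenal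
Product: 27 (3R,6'R)-7,8-didehydro-β,ε-caroten-3-ol (all-E; crocoxanthin), via ylide 25 (not isolated), via 11Z isomer 26 (not isolated)
Conditions: NaOMe (2.2 equiv), MeOH/CH2Cl2, 0 °C → rt; then heptane/EtOAc, reflux, Ar, dark; crystallisation
Reagents that add atoms: none
Why: Wittig olefination forms C11=C12 and completes the C40 chain; the sterically hindered 11Z isomer should isomerise thermally to the all-E compound, and both stereocentres are remote from the reacting centres.

## Compound list

1 | 3-methoxy-3-methylbutan-1-ol | COC(C)(C)CCO | starting material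
2 | 3-methoxy-3-methylbutanal | COC(C)(C)CC=O | intermediate
3 | 1-methoxy-1,3-bis[(trimethylsilyl)oxy]buta-1,3-diene | COC(O[Si](C)(C)C)=CC(=C)O[Si](C)(C)C | starting material
4 | methyl (2Z,5S)-7-methoxy-7-methyl-3,5-bis[(trimethylsilyl)oxy]oct-2-enoate (enol ether geometry of no consequence) | COC(=O)/C=C(\O[Si](C)(C)C)C[C@@H](O[Si](C)(C)C)CC(C)(C)OC | intermediate
5 | methyl (4S)-2-hydroxy-6,6-dimethyl-4-[(trimethylsilyl)oxy]cyclohex-1-ene-1-carboxylate (held as its titanium chelate) | COC(=O)C1=C(O)C[C@@H](O[Si](C)(C)C)CC1(C)C | intermediate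
6 | methyl (4S)-2,4-dihydroxy-6,6-dimethylcyclohex-1-ene-1-carboxylate | COC(=O)C1=C(O)C[C@@H](O)CC1(C)C | intermediate
7 | methyl (4S)-4-[(tert-butyldimethylsilyl)oxy]-2-hydroxy-6,6-dimethylcyclohex-1-ene-1-carboxylate | COC(=O)C1=C(O)C[C@@H](O[Si](C)(C)C(C)(C)C)CC1(C)C | intermediate
8 | methyl (4S)-4-[(tert-butyldimethylsilyl)oxy]-2-[(diethoxyphosphoryl)oxy]-6,6-dimethylcyclohex-1-ene-1-carboxylate | COC(=O)C1=C(OP(=O)(OCC)OCC)C[C@@H](O[Si](C)(C)C(C)(C)C)CC1(C)C | intermediate
9 | methyl (4R)-4-[(tert-butyldimethylsilyl)oxy]-2,6,6-trimethylcyclohex-1-ene-1-carboxylate | COC(=O)C1=C(C)C[C@@H](O[Si](C)(C)C(C)(C)C)CC1(C)C | intermediate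
10 | {(4R)-4-[(tert-butyldimethylsilyl)oxy]-2,6,6-trimethylcyclohex-1-en-1-yl}methanol | OCC1=C(C)C[C@@H](O[Si](C)(C)C(C)(C)C)CC1(C)C | intermediate
11 | (4R)-4-[(tert-butyldimethylsilyl)oxy]-2,6,6-trimethylcyclohex-1-ene-1-carbaldehyde | O=CC1=C(C)C[C@@H](O[Si](C)(C)C(C)(C)C)CC1(C)C | intermediate
12 | tert-butyl{[(1R)-4-ethynyl-3,5,5-trimethylcyclohex-3-en-1-yl]oxy}dimethylsilane | C#CC1=C(C)C[C@@H](O[Si](C)(C)C(C)(C)C)CC1(C)C | intermediate
13 | ethyl acetoacetate | CCOC(=O)CC(C)=O | starting material
14 | ethyl (2E)-3-{[(trifluoromethyl)sulfonyl]oxy}but-2-enoate | CCOC(=O)/C=C(\C)OS(=O)(=O)C(F)(F)F | intermediate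
15 | ethyl (2E)-5-{(4R)-4-[(tert-butyldimethylsilyl)oxy]-2,6,6-trimethylcyclohex-1-en-1-yl}-3-methylpent-2-en-4-ynoate | CCOC(=O)/C=C(\C)C#CC1=C(C)C[C@@H](O[Si](C)(C)C(C)(C)C)CC1(C)C | intermediate
16 | (2E)-5-{(4R)-4-[(tert-butyldimethylsilyl)oxy]-2,6,6-trimethylcyclohex-1-en-1-yl}-3-methylpent-2-en-4-yn-1-ol | OC/C=C(\C)C#CC1=C(C)C[C@@H](O[Si](C)(C)C(C)(C)C)CC1(C)C | intermediate
17 | {(2E)-5-[(4R)-4-hydroxy-2,6,6-trimethylcyclohex-1-en-1-yl]-3-methylpent-2-en-4-yn-1-yl}triphenylphosphonium bromide | [Br-].c1ccccc1[P+](c1ccccc1)(c1ccccc1)C/C=C(\C)C#CC1=C(C)C[C@@H](O)CC1(C)C | intermediate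
18 | (3E)-4-[(1R)-2,6,6-trimethylcyclohex-2-en-1-yl]but-3-en-2-one ((R)-α-ionone) | CC1=CCCC(C)(C)[C@H]1/C=C/C(C)=O | starting material
19 | (1E)-3-methyl-1-[(1R)-2,6,6-trimethylcyclohex-2-en-1-yl]penta-1,4-dien-3-ol (both carbinol epimers) | CC1=CCCC(C)(C)[C@H]1/C=C/C(C)(O)C=C | intermediate
20 | {(2E,4E)-3-methyl-5-[(1R)-2,6,6-trimethylcyclohex-2-en-1-yl]penta-2,4-dien-1-yl}triphenylphosphonium bromide | [Br-].CC1=CCCC(C)(C)[C@H]1/C=C/C(C)=C/C[P+](c1ccccc1)(c1ccccc1)c1ccccc1 | intermediate
21 | (2E,4E,6E)-2,7-dimethylocta-2,4,6-trienedial | O=C/C(C)=C/C=C/C=C(C)/C=O | starting material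
22 | ylide of 20: {(2E,4E)-3-methyl-5-[(1R)-2,6,6-trimethylcyclohex-2-en-1-yl]penta-2,4-dien-1-ylidene}triphenylphosphorane | CC1=CCCC(C)(C)[C@H]1/C=C/C(C)=C/[CH-][P+](c1ccccc1)(c1ccccc1)c1ccccc1 | intermediate
23 | (2E,4E,6E,8Z,10E,12E)-2,7,11-trimethyl-13-[(1R)-2,6,6-trimethylcyclohex-2-en-1-yl]trideca-2,4,6,8,10,12-hexaenal | CC1=CCCC(C)(C)[C@H]1/C=C/C(C)=C/C=C\C(C)=C\C=C\C=C(C)\C=O | intermediate
24 | (2E,4E,6E,8E,10E,12E)-2,7,11-trimethyl-13-[(1R)-2,6,6-trimethylcyclohex-2-en-1-yl]trideca-2,4,6,8,10,12-hexaenal | CC1=CCCC(C)(C)[C@H]1/C=C/C(C)=C/C=C/C(C)=C/C=C/C=C(C)/C=O | intermediate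
25 | ylide of 17: {(2E)-5-[(4R)-4-hydroxy-2,6,6-trimethylcyclohex-1-en-1-yl]-3-methylpent-2-en-4-yn-1-ylidene}triphenylphosphorane | c1ccccc1[P+](c1ccccc1)(c1ccccc1)[CH-]/C=C(\C)C#CC1=C(C)C[C@@H](O)CC1(C)C | intermediate
26 | (3R,6'R,11Z)-7,8-didehydro-β,ε-caroten-3-ol | CC1=CCCC(C)(C)[C@H]1/C=C/C(C)=C/C=C/C(C)=C/C=C/C=C(C)/C=C\C=C(/C)C#CC1=C(C)C[C@@H](O)CC1(C)C | intermediate
27 | (3R,6'R)-7,8-didehydro-β,ε-caroten-3-ol (all-E; crocoxanthin) | CC1=CCCC(C)(C)[C@H]1/C=C/C(C)=C/C=C/C(C)=C/C=C/C=C(C)/C=C/C=C(\C)C#CC1=C(C)C[C@@H](O)CC1(C)C | target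

## Step count and risks

Total: 15 steps. Longest linear sequence: 11 steps (steps 1–7, 9–11 and 15).

**Step 2 (key step).** What may go wrong: residual THF, isopropoxide and BINOL temper the TiCl4, so the tertiary ether ionises incompletely. Unconsumed aldehyde may then undergo a racemic TiCl4-promoted aldol addition, which erodes the enantiomeric purity. The tertiary cation may also lose a proton or fragment (retro-Prins) before it is captured at C6, and the β-oxygen at C3 may be eliminated on warming. Fallback (sets out from 2 and 3, returns at 4): the telescoped cascade is replaced by a stop-and-go sequence in which each bond is made by a reaction that is established on its own. The Ti(OiPr)4/(R)-BINOL aldol addition is run alone and quenched with CF3CO2H, which should give the isolable δ-hydroxy-β-keto ester methyl (5S)-5-hydroxy-7-methoxy-7-methyl-3-oxooctanoate F1; this can be purified and its enantiomeric purity checked and, if needed, raised. Me3SiCl/Et3N then converts F1 into the bis-silyl compound 4, free of catalyst and THF. Compound 4 is cyclised in a separate flask with TiCl4 in pure CH2Cl2 at low temperature (Lewis-acid tert-alkylation of a silyl enol ether) to give 6.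

**Step 15.** What may go wrong: Z double bonds form at C11=C12, the 9E enyne partly isomerises to 9Z during the thermal equilibration, and the polyene aldehyde degrades under base. Fallback (sets out from 16, returns at 27): the Wittig reaction is replaced by an E-selective Horner–Wadsworth–Emmons olefination that needs no acidic salt formation and no thermal isomerisation. Alcohol 16 is converted with CBr4/PPh3 into tert-butyl({(1R)-4-[(3E)-5-bromo-3-methylpent-3-en-1-yn-1-yl]-3,5,5-trimethylcyclohex-3-en-1-yl}oxy)dimethylsilane F2. Michaelis–Arbuzov reaction with P(OEt)3 gives diethyl [(2E)-5-{(4R)-4-[(tert-butyldimethylsilyl)oxy]-2,6,6-trimethylcyclohex-1-en-1-yl}-3-methylpent-2-en-4-yn-1-yl]phosphonate F3. Deprotonation with NaN(SiMe3)2 in THF at −78 °C and addition of aldehyde 24 should give (3R,6'R)-3-[(tert-butyldimethylsilyl)oxy]-7,8-didehydro-β,ε-carotene F4, and Bu4NF in THF then frees the alcohol 27.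

**Step 7.** What may go wrong: the bulky lithiated diazo reagent adds poorly to the hindered, fully substituted enal, and γ-deprotonation to the dienolate returns aldehyde. Fallback (sets out from 11, returns at 12): the carbene rearrangement is replaced by an enol phosphate elimination. MeMgBr adds to 11 to give 1-{(4R)-4-[(tert-butyldimethylsilyl)oxy]-2,6,6-trimethylcyclohex-1-en-1-yl}ethan-1-ol F5 (both carbinol epimers). Dess–Martin oxidation gives the methyl ketone 1-{(4R)-4-[(tert-butyldimethylsilyl)oxy]-2,6,6-trimethylcyclohex-1-en-1-yl}ethan-1-one F6. Kinetic deprotonation at the methyl group with LiN(i-Pr)2 and trapping with ClP(O)(OEt)2 gives diethyl 1-{(4R)-4-[(tert-butyldimethylsilyl)oxy]-2,6,6-trimethylcyclohex-1-en-1-yl}ethenyl phosphate F7, which is not isolated; a second portion of LiN(i-Pr)2 eliminates diethyl phosphate to give alkyne 12.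

## Further compounds

F1 | step 2 | methyl (5S)-5-hydroxy-7-methoxy-7-methyl-3-oxooctanoate | COC(=O)CC(=O)C[C@@H](O)CC(C)(C)OC
F2 | step 15 | tert-butyl({(1R)-4-[(3E)-5-bromo-3-methylpent-3-en-1-yn-1-yl]-3,5,5-trimethylcyclohex-3-en-1-yl}oxy)dimethylsilane | BrC/C=C(\C)C#CC1=C(C)C[C@@H](O[Si](C)(C)C(C)(C)C)CC1(C)C
F3 | step 15 | diethyl [(2E)-5-{(4R)-4-[(tert-butyldimethylsilyl)oxy]-2,6,6-trimethylcyclohex-1-en-1-yl}-3-methylpent-2-en-4-yn-1-yl]phosphonate | CCOP(=O)(OCC)C/C=C(\C)C#CC1=C(C)C[C@@H](O[Si](C)(C)C(C)(C)C)CC1(C)C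
F4 | step 15 | (3R,6'R)-3-[(tert-butyldimethylsilyl)oxy]-7,8-didehydro-β,ε-carotene | CC1=CCCC(C)(C)[C@H]1/C=C/C(C)=C/C=C/C(C)=C/C=C/C=C(C)/C=C/C=C(\C)C#CC1=C(C)C[C@@H](O[Si](C)(C)C(C)(C)C)CC1(C)C
F5 | step 7 | 1-{(4R)-4-[(tert-butyldimethylsilyl)oxy]-2,6,6-trimethylcyclohex-1-en-1-yl}ethan-1-ol (both carbinol epimers) | CC(O)C1=C(C)C[C@@H](O[Si](C)(C)C(C)(C)C)CC1(C)C
F6 | step 7 | 1-{(4R)-4-[(tert-butyldimethylsilyl)oxy]-2,6,6-trimethylcyclohex-1-en-1-yl}ethan-1-one | CC(=O)C1=C(C)C[C@@H](O[Si](C)(C)C(C)(C)C)CC1(C)C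
F7 | step 7 | diethyl 1-{(4R)-4-[(tert-butyldimethylsilyl)oxy]-2,6,6-trimethylcyclohex-1-en-1-yl}ethenyl phosphate | C=C(OP(=O)(OCC)OCC)C1=C(C)C[C@@H](O[Si](C)(C)C(C)(C)C)CC1(C)C
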